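**Known so far.** The maple run is the very flask asked about, read up to 20.0 h.

- maple: E 0.15 M; D 0.165 M; Z 7.5 mM; the very flask that is asked about, followed so far
- flask: E 0.15 M; D 0.165 M; Z 7.50 mM; time 50 h

maple run (percent of the E charged)

| time / h | G / % | E / % | Q / % | D.G / % |
|---|---|---|---|---|
| 1.33 | 8 | 92 | 2 | 3 |
| 4.00 | 23 | 73 | 1 | 0 |
| 8.00 | 37 | 57 | 3 | 3 |
| 10.0 | 42 | 48 | 0 | 7 |
| 15.0 | 52 | 36 | 1 | 6 |
| 20.0 | 58 | 26 | 1 | 12 |

(standard deviation of a reading: 1.5 percentage points)

- the numbers in the tables scatter with a standard deviation of 1.5 percentage points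
- a reading or a percentage of D.G counts all its forms, free or not
- a reading or a percentage of E is of its free form alone

- where most of what was charged as E, at 50 h is found (G / E / Q / D.G)
- the largest share itself, whichever of these holds it, in percent of the E charged

**Fast rung.** By my reckoning, E decays first-order: the 26 % left at 20.0 h gives kE = 0.0674 /h, a half-life of 10.3 h.

**Slow rung.** G feeds D.G. Dividing the D.G reading of 12 % at 20.0 h by the mid-run G reading, 42 %, and then by that time gives kG = 0.0143 /h. This is a pseudo-first-order constant with c(D) taken as its charge, and its half-life of 48.5 h is longer than that of E. Q reads 1 % at 20.0 h, below the scatter, so it stays off the ladder.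

**Hand-over time.** Control passes when kE·c(E) equals kG·c(G), so G is made as fast as it is used. This crossing, ln(kE/kG)/(kE − kG), falls at 29.2 h. In this reckoning G climbs before it and declines after it, while D.G gains. The asked time lies beyond it, but taking E as passing into G, G still holds 57.8 %, more than the 38.8 % beyond G and E.

The forecast gives G at 52 %: “it should still hold the most”.

**The flask.** At 50 h, G holds 57.0 % and D.G 30.5 %.

    E + D.G ⇌ E.D.G, settled at all times (K = 2.10 /M)
    D + G → D.G (k = 0.00160 /M/min)
    D.G → Q (k = 8.10 × 10⁻⁵ /min)
    E → G (k = 0.00110 /min)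
    E + Z → E.Z (k = 0.0890 /M/min)

At 9.83 h, before the reckoned hand-over at 29.2 h, G was made 5.06 times as fast as it was used, each step taken net; by 50 h, past it, with E at 3.65 %, that ratio was 0.387, and G had gone from 60.8 % at 25.0 h to 57.0 %. In the neighbour charged with 0.66 M of D, the reckoned kG scales to 0.0571 /h, which puts the reckoned hand-over earlier, at 16.1 h, and at 50 h that flask holds 15.1 % of G and 66.4 % of D.G.

(Readings and results are simulated with made-up constants; the scatter is artificial.)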